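## Analysis of the target

Compound 37 is numbered as follows. Ring A is C1–C5 plus the spiro carbon C10. C4 carries the methyl C18 and the C19 methylene of a five-membered lactone whose carbonyl C6 sits on C5. C10 carries the C20 methylene of a six-membered lactone whose carbonyl C7 sits on C8, and C9 joins C8 to C10. C8 and C13 are the bridgeheads of a bicyclo[3.2.1]octane with bridges C14, C15(=O)–C16(H)(C17H2OH) and C9–C11(OH)–C12.

There are eight stereocentres. On ring A, C19, C6 and C20 lie on one face and C18, H5 and C9 on the other. At C9, the hydrogen is antiperiplanar to C14 and C10 is antiperiplanar to C15. The C11 hydroxyl is equatorial on the chair of ring C (C8, C9, C11, C12, C13, C14), with H11 pointing at the C15–C16 bridge. C17 is endo, on the side of the C9–C11–C12 bridge.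

The sensitive groups are the β-hydroxy ketone C15/C16/C17 (loss of water to the enone, epimerization at C16), the two lactones (a free C20 hydroxyl can attack C6 and move the five-membered lactone), and C9, which is epimerizable while C11 is a ketone. The difficulty is the run of three congested carbons: the quaternary bridgehead C8 bearing a carboxyl, C9, and the quaternary spiro centre C10. The C8–C9 bond also joins two carbons that are each α to a carbonyl (C7 and C11), which simple enolate polarity cannot make.

The strategy rests on one feature. The five-membered ring C8, C15, C16, C13, C14 is a cyclopentadiene in disguise, spanned by the three-carbon unit C9–C11–C12 with oxygen on its central carbon. C8 is tied to C10, the neighbour of C9, through the C7 ester, so the two partners of an oxyallyl (4+3) cycloaddition can be held together by the very lactone the target needs.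

## Retrosynthetic reasoning

**37 back to 30 (no skeletal bond cut).** The C17 hydroxyl is kept as a benzyl ether (36) and the C11 hydroxyl as a silyl ether (35). The C15 ketone comes from the C15 alcohol 34, which is the hydroboration product of the C15=C16 alkene of 32. The C11 alcohol (31) comes from the C11 ketone 30. This leaves the β-hydroxy ketone to the last, neutral step. The forward steps must deliver hydride to C11 from the side of the C15=C16 bridge, and boron and hydrogen to the exo face of the alkene.

**30 to 28 (cut C8–C9 and C12–C13).** Both carbocyclic bridges are removed at once. What remains is a chloromethyl ketone on ring A and a cyclopenta-1,3-diene-1-carboxylate joined through the C20 ester. No other cut removes two rings and three stereocentres while leaving ring A untouched. The forward reaction must generate the oxyallyl cation 29 across C9–C11–C12 and bond its termini to C8 and C13 on one face of the diene.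

**28 to 18 and 26 (cut the C7–O ester bond).** This divides the molecule into the ring A hydroxy chloromethyl ketone 18 and the diene acid 26. The acylation must be the last step before the cycloaddition and must be run cold, because 26 is a reactive diene and 18 has a free hydroxyl next to a lactone.

**26 to 24, 23, 19 and 20 (cut C7–C8 and C16–C17).** The 1,3-relation of carboxyl and benzyloxymethyl on the five-membered ring is fixed by making the carboxyl from the enol triflate 24 of enone 23. Enone 23 arises from the vinylogous ester 19 and the carbanion 21 released from stannane 20. Carboxylating a substituted cyclopentadienide would give positional isomers; this route cannot.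

**18 to 17, 14, 11, 8 and 9 (cut C9–C10).** The C11 ketone is the ozonolysis product of the 1,1-disubstituted alkene of 17. The C20 alcohol is the reduced carboxyl of the resolved acid in salt 14. The C9–C10 bond is an ester enolate alkylation of 8 with the allylic dichloride 9. This makes the quaternary C10 with the arm trans to C6 and delivers all three arm carbons with the chlorine in place.

**8 to 7, 5, 3 and 4 (cut C3–C4 and C5–C10).** The lactone is the regioselective hydride reduction product of the cyclic anhydride 5, and 5 is the Diels–Alder adduct of dienoate 3 and anhydride 4. The anhydride is chosen over a β,β-disubstituted butenolide dienophile because it reacts readily, and the reduction then gives the same lactone. One cycloaddition sets the cis relation of C19, C6 and C20.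

**3 to 1 and 2 (cut the C1=C10 double bond).** A Wittig olefination supplies the tert-butyl ester, which later survives the hydride steps and is removed by acid.

**Absolute configuration.** The Diels–Alder step gives a racemate. It is resolved at acid 12 through the salt 14 with amine 13, the last point before the ring A fragment meets the achiral diene.

## Alternatives that were turned down

**Alternative 1:** Disconnection of C9–C10.
- Forward key step: zerovalent palladium inserts into a C9 vinyl bromide held on the C20 ester. The vinylpalladium adds 6-exo to the C1=C10 alkene of ring A, and β-hydride loss toward C2 gives the spiro unsaturated lactone A1 with two acetal arms.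
- For: the reaction type is well established for quaternary spiro centres, it is catalytic, and the face of attack is set by the existing cis-fused lactone. On reliability of the key step it is stronger than the chosen route.
- Against: it forms one bond, one ring and one stereocentre. A1 still lacks the whole bicyclo[3.2.1]octane (C8, C9, C11, C13, C16 open), so a second ring-forming key step and the C17 carbon must follow. The extra C1=C2 alkene must be hydrogenated while C8=C9 survives.
- Comparison: the chosen cycloaddition closes both carbocyclic rings and sets three stereocentres in one step, and six further steps finish the target. The price is an untested step.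

**Alternative 2:** Disconnection of the C19–O bond, taken last.
- Forward key step: Pd(OAc)2 with an N-acyl amino acid ligand and a peroxide oxidant in a fluorinated alcohol. The C6 carboxylate directs palladation of a C–H bond of one geminal methyl on C4, and C–O bond formation gives the bis-lactone A2.
- For: ring A could come from a simple gem-dimethyl acid with no early handling of the C19 oxidation level. On economy of ring A it is stronger than the chosen route.
- Against: C4 becomes a stereocentre only here, so two diastereotopic methyl groups must be told apart late on a finished pentacycle. A peroxide meets a ketone. A2 lacks C17, which then needs a stereocontrolled hydroxymethylation at the enolizable C16. The step contributes nothing to the bicyclo[3.2.1]octane.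
- Comparison: the chosen route fixes C4 at the outset in the Diels–Alder step and carries C17 on the diene.

**Alternative 3:** Disconnection of C9–C11 and C8–C15.
- Forward key step: SmI2 reduces one aldehyde arm of a symmetric dialdehyde to a ketyl, which adds to C9 of an unsaturated spiro lactone. The samarium enolate at C8 then adds to the second aldehyde, giving the diol A3.
- For: reductive ketyl–enoate and aldol cascades are established reaction types. Two rings and four stereocentres form at once, and the C11 hydroxyl arrives at the right oxidation level. On precedent it is stronger than the chosen key step.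
- Against: A3 is 17-nor and carries two secondary alcohols to differentiate. C15 oxidation and a stereocontrolled hydroxymethylation at C16 (prone to dehydration) add four or five steps. The two aldehyde arms are distinguished by the substrate alone.
- Comparison: the chosen route has C17 and the C15=C16 alkene in place after the key step, and one hydroboration then sets the C15 oxygen and the C16 configuration.

Key step: step 14

Assumption: with one enantiomer of amine 13, the less soluble 1-phenylethylammonium salt is taken to be that of the acid with the configuration drawn in 14; that enantiomer, which is not assigned in advance, is used in step 7.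

## Route

Step 1
Reactants: 1 acrolein (prop-2-enal); 2 tert-butyl (triphenylphosphoranylidene)acetate
Product: 3 tert-butyl (2E)-penta-2,4-dienoate
Conditions: CH2Cl2, 0 °C → rt
Reagents that add atoms: none
Why: Wittig olefination of the aldehyde with a stabilized ylide should give the (E)-dienoate; the tert-butyl ester is chosen because it survives hydride and is later removed by acid.

Step 2
Reactants: 3 tert-butyl (2E)-penta-2,4-dienoate; 4 citraconic anhydride (3-methylfuran-2,5-dione)
Product: 5 racemic all-cis anhydride ester (tert-butyl 3a-methyl-1,3-dioxo-1,3,3a,4,7,7a-hexahydro-2-benzofuran-7-carboxylate; C19, C6 and C20 on one face)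
Conditions: PhMe, BHT (cat.), 120 °C, sealed tube
Reagents that add atoms: none
Why: Thermal Diels–Alder reaction forming C3–C4 and C5–C10. The substituted diene terminus should bond to the unsubstituted carbon of the anhydride (steric and polar preference), and endo approach places the ester cis to the anhydride, so C4, C5 and C10 are set all-cis as a racemate.

Step 3
Reactants: 5 racemic all-cis anhydride ester
Product: 7 racemic cis-fused lactone ester (tert-butyl 3a-methyl-1-oxo-1,3,3a,4,7,7a-hexahydro-2-benzofuran-7-carboxylate), via hydroxy acid 6 (not isolated)
Conditions: NaBH4, THF, 0 °C; then 2 M HCl, rt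
Reagents that add atoms: none
Why: Hydride reduction of an unsymmetrical cyclic anhydride, which should occur at the carbonyl flanked by the fully substituted carbon (C19). The C6 carbonyl is in addition shielded by the cis ester; acid closes hydroxy acid 6 to the lactone and the tert-butyl ester is not reduced.

Step 4
Reactants: 7 racemic cis-fused lactone ester
Product: 8 racemic saturated lactone ester (tert-butyl 3a-methyl-1-oxooctahydro-2-benzofuran-7-carboxylate)
Conditions: H2 (1 atm), Pd/C, EtOAc, rt
Reagents that add atoms: none
Why: Catalytic hydrogenation removes the only alkene, so that the later ozonolysis and the cycloaddition meet no second alkene; no stereocentre is formed.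

Step 5
Reactants: 8 racemic saturated lactone ester; 9 3-chloro-2-(chloromethyl)prop-1-ene
Product: 11 racemic C10-alkylated lactone ester (2-(chloromethyl)allyl arm trans to C6 and tert-butyl ester cis to C6), via lithium enolate 10 (not isolated)
Conditions: LiN(iPr)2, THF, −78 °C; then 9 (4 equiv), DMPU, −78 → −20 °C
Reagents that add atoms: none
Why: Ester enolate alkylation with an allylic chloride forms C9–C10 and the quaternary centre. The electrophile should enter the exocyclic enolate anti to the C5–C6 bond and to the axial C19 methylene, so the arm ends trans to C6. The less hindered C10–H is removed in preference to C5–H, and excess 9 prevents double alkylation.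

Step 6
Reactants: 11 racemic C10-alkylated lactone ester
Product: 12 racemic C20 carboxylic acid
Conditions: CF3CO2H/CH2Cl2 (1:4), 0 °C
Reagents that add atoms: none
Why: Acidolysis of the tert-butyl ester with loss of isobutene; the lactone and the allylic chloride are inert. The alkene is deactivated toward protonation by the allylic chlorine, so it should survive a short exposure.

Step 7
Reactants: 12 racemic C20 carboxylic acid; 13 1-phenylethylamine (the enantiomer that leads to crystallization of the wanted acid as its salt)
Product: 14 1-phenylethylammonium salt of the acid with the ring A configuration of 37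
Conditions: 13 (1 equiv), EtOAc/i-PrOH, rt; recrystallization
Reagents that add atoms: none
Why: Classical resolution by crystallization of diastereomeric ammonium carboxylates; it fixes the absolute configuration of C4, C5 and C10 before the fragment meets the achiral diene.

Step 8
Reactants: 14 1-phenylethylammonium salt of the resolved acid
Product: 17 C20 alcohol (7-[2-(chloromethyl)prop-2-en-1-yl]-7-(hydroxymethyl)-3a-methylhexahydro-2-benzofuran-1(3H)-one), via carboxylic acid 15 (not isolated), via acid chloride 16 (not isolated)
Conditions: EtOAc/1 M HCl; (COCl)2, DMF (cat.), CH2Cl2, 0 °C → rt; NaBH4, THF/DMF, −20 °C; AcOH quench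
Reagents that add atoms: none
Why: The acid chloride is reduced by borohydride far faster than the lactone, so only C20 is reduced; borane is avoided because of the alkene. The cold acidic quench keeps the new hydroxyl from attacking C6.

Step 9
Reactants: 17 C20 alcohol
Product: 18 ring A hydroxy chloromethyl ketone (7-(3-chloro-2-oxopropyl)-7-(hydroxymethyl)-3a-methylhexahydro-2-benzofuran-1(3H)-one)
Conditions: O3, CH2Cl2, −78 °C; then Me2S, −78 °C → rt
Reagents that add atoms: ozone O=[O+][O-]
Why: Ozonolysis of the only alkene, a 1,1-disubstituted one, gives the ketone and formaldehyde and turns the allylic chloride into the α-chloro ketone. 18 may sit partly as its five-membered hemiketal, which does not matter for the next step.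

Step 10
Reactants: 19 3-ethoxycyclopent-2-en-1-one; 20 tributyl[(benzyloxy)methyl]stannane
Product: 23 3-[(benzyloxy)methyl]cyclopent-2-en-1-one, via (benzyloxymethyl)lithium 21 (not isolated), via tertiary carbinol 22 (not isolated)
Conditions: 20, n-BuLi, THF, −78 °C; then 19, −78 → 0 °C; then 1 M HCl
Reagents that add atoms: water O
Why: Stork–Danheiser transposition: tin–lithium exchange gives the α-alkoxy organolithium, which adds 1,2 to the vinylogous ester. Acid hydrolysis of the enol ether with loss of ethanol gives the 3-substituted enone.

Step 11
Reactants: 23 3-[(benzyloxy)methyl]cyclopent-2-en-1-one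
Product: 24 4-[(benzyloxy)methyl]cyclopenta-1,4-dien-1-yl trifluoromethanesulfonate
Conditions: LiN(iPr)2, THF, −78 °C; PhNTf2, −78 → 0 °C
Reagents that add atoms: N-phenylbis(trifluoromethanesulfonimide) O=S(=O)(N(c1ccccc1)S(=O)(=O)C(F)(F)F)C(F)(F)F
Why: Kinetic α′-deprotonation of the enone and O-sulfonylation of the cross-conjugated dienolate. The triflate marks the carbon that becomes C8, in a fixed 1,3-relation to the benzyloxymethyl carbon.

Step 12
Reactants: 24 4-[(benzyloxy)methyl]cyclopenta-1,4-dien-1-yl trifluoromethanesulfonate
Product: 26 3-[(benzyloxy)methyl]cyclopenta-1,3-diene-1-carboxylic acid, via cross-conjugated acid tautomer 25 (not isolated)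
Conditions: Pd(OAc)2 (cat.), PPh3, CO (1 atm), Et3N, DMF/H2O, rt; cold acidic work-up, used at once
Reagents that add atoms: carbon monoxide [C-]#[O+]; water O
Why: Palladium-catalysed hydroxycarbonylation of an enol triflate (oxidative addition to zerovalent palladium, CO insertion, hydrolysis of the acylpalladium). The first-formed acid 25 should pass by a [1,5]-hydrogen shift into the linearly conjugated tautomer 26.

Step 13
Reactants: 18 ring A hydroxy chloromethyl ketone; 26 3-[(benzyloxy)methyl]cyclopenta-1,3-diene-1-carboxylic acid
Product: 28 ring A chloromethyl ketone dienyl ester (C20 ester of 18 with 26), via diene acid chloride 27 (not isolated)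
Conditions: 26, 1-chloro-N,N,2-trimethylprop-1-en-1-amine, CH2Cl2, 0 °C; then 18, 2,6-lutidine, −20 → 0 °C; used at once
Reagents that add atoms: none
Why: Acylation of the primary neopentyl alcohol by an acid chloride made under neutral conditions. The hindered pyridine base cannot displace the chloride of the chloromethyl ketone, and the cold keeps the diene from Diels–Alder dimerization. Any hemiketal form of 18 drains through the open hydroxy ketone.

Step 14
Reactants: 28 ring A chloromethyl ketone dienyl ester
Product: 30 pentacyclic C11 ketone with C15=C16 alkene and C17 benzyl ether, via oxyallyl cation 29 (not isolated)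
Conditions: Et3N (3 equiv), CF3CH2OH, 0.005 M, 0 °C → rt
Reagents that add atoms: none
Why: Proposed new method: Et3N in CF3CH2OH enolizes the chloromethyl ketone reversibly toward C9 and the ionizing solvent helps chloride leave C12, giving the 2-oxyallyl cation 29 (C9–C11–C12), which the tethered diene captures in a (4+3) cycloaddition, in concert or with C12–C13 first (the allyl cation left behind is tertiary at C16 and is closed by the C9 enolate at C8); the closest known reaction type is the intramolecular (4+3) cycloaddition of oxyallyl cations from α-halo ketones with alkyl-tethered furans or dienes, which has not been shown for an ester-tethered cyclopenta-1,3-diene-1-carboxylate. The six-membered lactone (C8, C9, C10, C20, O, C7) closes as the tether ring when C8–C9 forms, with the ester in its lactone-type rotamer. The seven-membered carbocycle (C8, C9, C11, C12, C13, C16, C15) closes by suprafacial bonding of both cation termini to the diene termini, C14 becoming the one-carbon bridge of the bicyclo[3.2.1]octenone. C8 and C13 are set together by this suprafacial addition, and the diene face is chosen by C10: C20 must rise toward C8, the bulky C5 branch lies in the cation plane anti to C11, and C1 points away from the diene. C9 follows from the cation geometry (C10 syn to the oxygen, which avoids allylic strain with C12) and an extended approach in which C14 and not C15=C16 lies over the oxygen, so that C10 ends anti to C15. Regioselectivity is secured by the tether, since C9 can reach only C8, and by the benzyloxymethyl group, since only the tautomer with C8=C15 and C16=C13 offers an unsubstituted terminus C13 to C12 (the tautomers interconvert under the basic conditions and are drained through this one). High dilution and low temperature are needed to keep Diels–Alder dimerization of the diene and intermolecular alkylation behind the ring closure.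

Step 15
Reactants: 30 pentacyclic C11 ketone
Product: 31 C11 alcohol (hydroxyl equatorial on ring C and H11 toward the C15=C16 bridge)
Conditions: NaBH4, THF/EtOH (4:1), −40 °C; NH4Cl quench
Reagents that add atoms: none
Why: Borohydride reduces the ketone and leaves both lactones at this temperature. Hydride should enter C11 from the side of the C15=C16 bridge, anti to the axial C10 substituent on C9 that blocks the other face, which sets C11 by substrate control; the cold neutral quench keeps C9 from epimerizing.

Step 16
Reactants: 31 C11 alcohol
Product: 32 C11 triethylsilyl ether
Conditions: TESOTf, 2,6-lutidine, CH2Cl2, −78 → 0 °C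
Reagents that add atoms: triethylsilyl trifluoromethanesulfonate CC[Si](CC)(CC)OS(=O)(=O)C(F)(F)F
Why: Silylation of a hindered secondary alcohol with a silyl triflate; it keeps C11 out of the later oxidation at C15.

Step 17
Reactants: 32 C11 triethylsilyl ether
Product: 34 C15 alcohol (exo hydroxyl and C17 endo on C16), via alkylborane 33 (not isolated)
Conditions: BH3·THF, THF, 0 °C → rt; then NaBO3·4H2O, THF/H2O, rt
Reagents that add atoms: sodium perborate [Na+].[O-]OB=O
Why: Hydroboration–oxidation of the trisubstituted alkene. Boron should add to the less substituted C15 and hydrogen to C16, both from the exo face turned to C14, because the endo face is covered by the C9–C11–C12 bridge and the axial H11; this sets C16 with C17 endo. Perborate oxidizes the C–B bond with retention without opening the lactones.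

Step 18
Reactants: 34 C15 alcohol
Product: 35 C15 ketone with C11 silyl ether and C17 benzyl ether
Conditions: Dess–Martin periodinane, NaHCO3, CH2Cl2, 0 °C → rt
Reagents that add atoms: none
Why: Oxidation of the secondary alcohol under buffered, near-neutral conditions, which should neither epimerize C16 nor eliminate the β-benzyloxy group.

Step 19
Reactants: 35 C15 ketone with C11 silyl ether and C17 benzyl ether
Product: 36 C11 alcohol C15 ketone with C17 benzyl ether
Conditions: HF·pyridine, pyridine, THF, 0 °C → rt
Reagents that add atoms: none
Why: Buffered fluoride cleavage of the triethylsilyl ether; the benzyl ether, the ketone and both lactones are stable to it.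

Step 20
Reactants: 36 C11 alcohol C15 ketone with C17 benzyl ether
Product: 37 CNP0555433.1
Conditions: H2 (1 atm), Pd(OH)2/C, EtOAc, rt
Reagents that add atoms: none
Why: Hydrogenolysis of the benzyl ether under neutral conditions frees the C17 hydroxyl last, so the β-hydroxy ketone is never exposed to acid or base.

## Compound list

1 | acrolein (prop-2-enal) | C=CC=O | starting material
2 | tert-butyl (triphenylphosphoranylidene)acetate | CC(C)(C)OC(=O)C=P(c1ccccc1)(c1ccccc1)c1ccccc1 | starting material
3 | tert-butyl (2E)-penta-2,4-dienoate | C=C/C=C/C(=O)OC(C)(C)C | intermediate
4 | citraconic anhydride (3-methylfuran-2,5-dione) | CC1=CC(=O)OC1=O | starting material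
5 | racemic all-cis anhydride ester, tert-butyl 3a-methyl-1,3-dioxo-1,3,3a,4,7,7a-hexahydro-2-benzofuran-7-carboxylate (one enantiomer drawn) | C[C@@]12CC=C[C@H](C(=O)OC(C)(C)C)[C@@H]1C(=O)OC2=O | intermediate
6 | racemic hydroxy acid from hydride attack at C19 of 5 (one enantiomer drawn) | C[C@@]1(CO)CC=C[C@H](C(=O)OC(C)(C)C)[C@@H]1C(=O)O | intermediate (not isolated)
7 | racemic cis-fused lactone ester, tert-butyl 3a-methyl-1-oxo-1,3,3a,4,7,7a-hexahydro-2-benzofuran-7-carboxylate (one enantiomer drawn) | C[C@@]12CC=C[C@H](C(=O)OC(C)(C)C)[C@@H]1C(=O)OC2 | intermediate
8 | racemic saturated lactone ester, tert-butyl 3a-methyl-1-oxooctahydro-2-benzofuran-7-carboxylate (one enantiomer drawn) | C[C@@]12CCC[C@H](C(=O)OC(C)(C)C)[C@@H]1C(=O)OC2 | intermediate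
9 | 3-chloro-2-(chloromethyl)prop-1-ene | ClCC(=C)CCl | starting material
10 | lithium enolate of 8 at C10 | C[C@@]12CCCC(=C(O[Li])OC(C)(C)C)[C@@H]1C(=O)OC2 | intermediate (not isolated)
11 | racemic C10-alkylated lactone ester, arm trans to C6 (one enantiomer drawn) | C[C@@]12CCC[C@](CC(=C)CCl)(C(=O)OC(C)(C)C)[C@@H]1C(=O)OC2 | intermediate
12 | racemic C20 carboxylic acid (one enantiomer drawn) | C[C@@]12CCC[C@](CC(=C)CCl)(C(=O)O)[C@@H]1C(=O)OC2 | intermediate
13 | 1-phenylethylamine (one enantiomer; amine stereochemistry not shown here or in 14) | CC(N)c1ccccc1 | starting material
14 | 1-phenylethylammonium salt of the resolved acid | C[C@@]12CCC[C@](CC(=C)CCl)(C(=O)[O-])[C@@H]1C(=O)OC2.CC([NH3+])c1ccccc1 | intermediate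
15 | resolved C20 carboxylic acid | C[C@@]12CCC[C@](CC(=C)CCl)(C(=O)O)[C@@H]1C(=O)OC2 | intermediate (not isolated)
16 | C20 acid chloride | C[C@@]12CCC[C@](CC(=C)CCl)(C(Cl)=O)[C@@H]1C(=O)OC2 | intermediate (not isolated)
17 | C20 alcohol, 7-[2-(chloromethyl)prop-2-en-1-yl]-7-(hydroxymethyl)-3a-methylhexahydro-2-benzofuran-1(3H)-one | C[C@@]12CCC[C@](CC(=C)CCl)(CO)[C@@H]1C(=O)OC2 | intermediate
18 | ring A hydroxy chloromethyl ketone, 7-(3-chloro-2-oxopropyl)-7-(hydroxymethyl)-3a-methylhexahydro-2-benzofuran-1(3H)-one | C[C@@]12CCC[C@](CC(=O)CCl)(CO)[C@@H]1C(=O)OC2 | intermediate
19 | 3-ethoxycyclopent-2-en-1-one | CCOC1=CC(=O)CC1 | starting material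
20 | tributyl[(benzyloxy)methyl]stannane | CCCC[Sn](CCCC)(CCCC)COCc1ccccc1 | starting material
21 | (benzyloxymethyl)lithium | [Li]COCc1ccccc1 | intermediate (not isolated)
22 | 1-[(benzyloxy)methyl]-3-ethoxycyclopent-2-en-1-ol (formed as its lithium alkoxide) | CCOC1=CC(O)(COCc2ccccc2)CC1 | intermediate (not isolated)
23 | 3-[(benzyloxy)methyl]cyclopent-2-en-1-one | O=C1C=C(COCc2ccccc2)CC1 | intermediate
24 | 4-[(benzyloxy)methyl]cyclopenta-1,4-dien-1-yl trifluoromethanesulfonate | O=S(=O)(OC1=CCC(COCc2ccccc2)=C1)C(F)(F)F | intermediate
25 | 4-[(benzyloxy)methyl]cyclopenta-1,4-diene-1-carboxylic acid | OC(=O)C1=CCC(COCc2ccccc2)=C1 | intermediate (not isolated)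
26 | 3-[(benzyloxy)methyl]cyclopenta-1,3-diene-1-carboxylic acid | OC(=O)C1=CC(COCc2ccccc2)=CC1 | intermediate
27 | 3-[(benzyloxy)methyl]cyclopenta-1,3-diene-1-carbonyl chloride | ClC(=O)C1=CC(COCc2ccccc2)=CC1 | intermediate (not isolated)
28 | ring A chloromethyl ketone dienyl ester | C[C@@]12CCC[C@](CC(=O)CCl)(COC(=O)C3=CC(COCc4ccccc4)=CC3)[C@@H]1C(=O)OC2 | intermediate
29 | oxyallyl cation across C9–C11–C12 | C[C@@]12CCC[C@](C=C([O-])[CH2+])(COC(=O)C3=CC(COCc4ccccc4)=CC3)[C@@H]1C(=O)OC2 | intermediate (not isolated)
30 | pentacyclic C11 ketone with C15=C16 alkene and C17 benzyl ether | C[C@@]12CCC[C@]3(COC(=O)[C@@]45C[C@@H](CC(=O)[C@H]43)C(COCc6ccccc6)=C5)[C@@H]1C(=O)OC2 | intermediate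
31 | C11 alcohol | C[C@@]12CCC[C@]3(COC(=O)[C@@]45C[C@@H](C[C@@H](O)[C@H]43)C(COCc6ccccc6)=C5)[C@@H]1C(=O)OC2 | intermediate
32 | C11 triethylsilyl ether | C[C@@]12CCC[C@]3(COC(=O)[C@@]45C[C@@H](C[C@@H](O[Si](CC)(CC)CC)[C@H]43)C(COCc6ccccc6)=C5)[C@@H]1C(=O)OC2 | intermediate
33 | C15 alkylborane | C[C@@]12CCC[C@]3(COC(=O)[C@@]45C[C@@H](C[C@@H](O[Si](CC)(CC)CC)[C@H]43)[C@@H](COCc6ccccc6)[C@@H]5B)[C@@H]1C(=O)OC2 | intermediate (not isolated)
34 | C15 alcohol | C[C@@]12CCC[C@]3(COC(=O)[C@@]45C[C@@H](C[C@@H](O[Si](CC)(CC)CC)[C@H]43)[C@@H](COCc6ccccc6)[C@@H]5O)[C@@H]1C(=O)OC2 | intermediate
35 | C15 ketone with C11 silyl ether and C17 benzyl ether | C[C@@]12CCC[C@]3(COC(=O)[C@@]45C[C@@H](C[C@@H](O[Si](CC)(CC)CC)[C@H]43)[C@@H](COCc6ccccc6)C5=O)[C@@H]1C(=O)OC2 | intermediate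
36 | C11 alcohol C15 ketone with C17 benzyl ether | C[C@@]12CCC[C@]3(COC(=O)[C@@]45C[C@@H](C[C@@H](O)[C@H]43)[C@@H](COCc6ccccc6)C5=O)[C@@H]1C(=O)OC2 | intermediate
37 | CNP0555433.1 | C[C@@]12CCC[C@]3(COC(=O)[C@@]45C[C@@H](C[C@@H](O)[C@H]43)[C@@H](CO)C5=O)[C@@H]1C(=O)OC2 | target

## Step count and least certain steps

Total step count: 20. Longest linear sequence: 17 steps (steps 1–9, 13 and 14–20); the diene acid branch is steps 10–12.

**Step 14 (key step, Proposed new method).**
- What may go wrong: the oxyallyl cation may be quenched by the solvent or collapse by Favorskii rearrangement before the electron-poor diene terminus bonds, because the ester must first turn into its lactone-type rotamer. The base may deprotonate the acidic diene and shift the tautomer population. Even if the rings close, a compact instead of an extended approach would give the wrong configuration at C9.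
- Fallback (known reactions only; sets out from 18, returns at 30): the two bonds are made one at a time with the five-membered ring carried as a cyclopentenone.
  - Zn in AcOH removes the chlorine of 18 to give the methyl ketone alcohol F1.
  - Carbodiimide esterification with commercial 3-oxocyclopent-1-ene-1-carboxylic acid gives the keto ester F2.
  - Catalytic KOtBu closes the six-membered lactone by intramolecular Michael addition of the C9 enolate to C8, which is β to the ring ketone, giving the spiro lactone diketone F3.
  - The kinetic bis-enolate at C12 and C13 (LiN(iPr)2, −78 °C) is coupled oxidatively with CuCl2 (divalent copper) to form C12–C13 and the bicyclo[3.2.1]octane-11,16-dione F4.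
  - (Benzyloxymethyl)lithium 21 with CeCl3 adds to the less hindered C16 ketone to give the carbinol F5, and dehydration with Burgess reagent toward C15 gives 30.

**Step 13.**
- What may go wrong: Diels–Alder dimerization of the diene acid or its chloride may outrun acylation of the hindered neopentyl hydroxyl, and base may let the C20 hydroxyl migrate onto C6.
- Fallback (sets out from 18, returns at 28): the diene is made only after the ester bond exists. 3-Oxocyclopent-1-ene-1-carboxylic acid and two equivalents of 21 give the stable 3-[(benzyloxy)methyl]-3-hydroxycyclopent-1-ene-1-carboxylic acid F6. Carbodiimide coupling with 18 gives the hydroxy ester F7, and Burgess dehydration of the tertiary allylic alcohol toward the ring methylene gives 28.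

**Step 5.**
- What may go wrong: deprotonation at C5, the lactone α-carbon, may compete with deprotonation at C10, giving recovered material or alkylation at the wrong carbon.
- Fallback (sets out from 8, returns at 11): the lactone is opened with one equivalent of NaOH to the sodium hydroxy carboxylate F8, in which C5 is α to a carboxylate and no longer acidic. LiN(iPr)2 then forms only the ester enolate, alkylation with 9 follows, and acidification recloses the lactone to 11.

**Step 15.**
- What may go wrong: poor facial selectivity, with hydride entering from the side of C10 and C14 and giving the axial alcohol.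
- Fallback (sets out from 30, returns at 31): the 11-epi alcohol F9 is inverted by a Mitsunobu reaction with formic acid to the formate F10, which is cleaved with NaHCO3 in methanol to 31.

**Step 7.**
- What may go wrong: the two diastereomeric salts may crystallize together, so that no enrichment results.
- Fallback (sets out from 12, returns at 17): the racemate is carried through the reduction of step 8 and resolved as the alcohol by lipase-catalysed acetylation with vinyl acetate. The faster-reacting enantiomer becomes its acetate (written as the acetate F11 of the unwanted enantiomer) and is separated from unreacted 17. Should the wanted alcohol be the one acetylated, the same lipase removes the acetate again in buffered methanol.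

## Further compounds

F1 | step 14 | ring A hydroxy methyl ketone | C[C@@]12CCC[C@](CC(C)=O)(CO)[C@@H]1C(=O)OC2
F2 | step 14 | C20 ester of F1 with 3-oxocyclopent-1-ene-1-carboxylic acid | C[C@@]12CCC[C@](CC(C)=O)(COC(=O)C3=CC(=O)CC3)[C@@H]1C(=O)OC2
F3 | step 14 | spiro lactone diketone from Michael addition of C9 to C8 | C[C@@]12CCC[C@]3(COC(=O)[C@]4(CC(=O)CC4)[C@H]3C(C)=O)[C@@H]1C(=O)OC2
F4 | step 14 | pentacyclic 11,16-dione | C[C@@]12CCC[C@]3(COC(=O)[C@@]45C[C@@H](CC(=O)[C@H]43)C(=O)C5)[C@@H]1C(=O)OC2
F5 | step 14 | C16 carbinol bearing the benzyloxymethyl group | C[C@@]12CCC[C@]3(COC(=O)[C@@]45C[C@@H](CC(=O)[C@H]43)C(O)(COCc6ccccc6)C5)[C@@H]1C(=O)OC2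
F6 | step 13 | 3-[(benzyloxy)methyl]-3-hydroxycyclopent-1-ene-1-carboxylic acid | OC(=O)C1=CC(O)(COCc2ccccc2)CC1
F7 | step 13 | C20 ester of 18 with F6 | C[C@@]12CCC[C@](CC(=O)CCl)(COC(=O)C3=CC(O)(COCc4ccccc4)CC3)[C@@H]1C(=O)OC2
F8 | step 5 | sodium hydroxy carboxylate from opening of the lactone of 8 (racemic, one enantiomer drawn) | C[C@@]1(CO)CCC[C@H](C(=O)OC(C)(C)C)[C@@H]1C(=O)[O-].[Na+]
F9 | step 15 | 11-epi alcohol | C[C@@]12CCC[C@]3(COC(=O)[C@@]45C[C@@H](C[C@H](O)[C@H]43)C(COCc6ccccc6)=C5)[C@@H]1C(=O)OC2
F10 | step 15 | C11 formate with the configuration of 31 | C[C@@]12CCC[C@]3(COC(=O)[C@@]45C[C@@H](C[C@@H](OC=O)[C@H]43)C(COCc6ccccc6)=C5)[C@@H]1C(=O)OC2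
F11 | step 7 | acetate of the enantiomer of 17 | C[C@]12CCC[C@@](CC(=C)CCl)(COC(C)=O)[C@H]1C(=O)OC2
A1 | alternative 1 | spiro unsaturated six-membered lactone bis-acetal | C[C@@]12CC=C[C@]3(COC(=O)C(CC(CC(OC)OC)CC(OC)OC)=C3)[C@@H]1C(=O)OC2
A2 | alternative 2 | 17-nor bis-lactone with C11 silyl ether | C[C@@]12CCC[C@]3(COC(=O)[C@@]45C[C@@H](C[C@@H](O[Si](C)(C)C(C)(C)C)[C@H]43)CC5=O)[C@@H]1C(=O)OC2
A3 | alternative 3 | 17-nor pentacyclic 11,15-diol | C[C@@]12CCC[C@]3(COC(=O)[C@@]45C[C@@H](C[C@@H](O)[C@H]43)C[C@@H]5O)[C@@H]1C(=O)OC2
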